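The easy step is a count. The partner charge divided by the substrate charge, 70.0% in Sunday's flask, is our ceiling: the most target the partner can pay for, in fractions of the substrate charged, if each target takes one partner. That makes partner the limiting reagent there. In Tuesday's flask the same ratio is 140%, more partner than substrate, and its target climbs to 98%, so the charge of substrate caps it there.

in all of them: substrate 0.40 M
- Sunday's: partner 0.28 M; temperature 25 °C; the very flask that is asked about, followed so far
- Tuesday's: partner 0.56 M; temperature 31 °C; run made earlier
- flask: partner 0.280 M; temperature 25 °C; time 50 min

- Sunday's (time / min: target / %, substrate / %): 2.50: 39, 55; 8.00: 67, 16; 15.0: 71, 6; 20.0: 70, 2; 30.0: 69, 0; 40.0: 73, 1; 50.0: 69, 1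
- Tuesday's (time / min: target / %, substrate / %): 0.833: 31, 67; 1.33: 42, 55; 2.00: 59, 36; 3.00: 72, 19; 4.00: 82, 14; 6.00: 92, 3; 10.0: 98, 0

(scatter of a reading: 2 percentage points)

- north: at 50 min add partner, 50.0% of the amount charged, then wait 50 min
- south: change nothing and wait 50 min more
- north-east: at 50 min take out 90% of the target then present, then wait 50 min
- west: at 50 min raise the temperature by 10 K, then wait 50 min

- target taken out counts as made
- the numbers in the tables scatter by 2 percentage points (one standard deviation)
- additions bring no volume worth counting

1. target, in percent of the substrate first charged, at 50 min
2. what to do for the largest gain in target; "none" if nothing gains more than 2 percentage points (north / south / north-east / west / none)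
3. target present, with what was taken out counted in, in percent of the substrate first charged, after south
4. target present, with what was taken out counted in, in percent of the substrate first charged, after west

The ceiling bounds Sunday's flask from above. From below, its five readings from 15.0 min on average 70.4%, and two standard errors under that stands 68.6%. To see whether that level can still move, we read the substrate's time constant off Sunday's first two readings, 4.45 min. Sunday's flask has run 11.2 of these by 50 min, and its target readings stayed level within their scatter of 2 percentage points while the substrate readings fell from 6% to 0%, which fits a flask short of partner. We therefore commit to the ceiling for now. South, west and north-east add no partner, so the ceiling stays. North lifts the partner ratio to 105%, past the substrate charge. Sunday's substrate reads 1% at 50.0 min, so the missing share stands in a form we do not read, and if it still takes up partner, as Tuesday's 98% suggests, we expect a gain of 30 points.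

The forecast gives 70% (range 68% to 72%), a central value at the top of our bracket, with 70% after south, 70% after west and north as best: “Waiting, heating or removing target supplies no partner”.

Sunday's flask gives 70.0%, with north best at 30 points, and 70.0% after south and 70.0% after west.

    substrate → intermediate (k = 0.00427 s⁻¹, Ea = 79.0 kJ mol⁻¹)
    partner + intermediate → target (k = 0.163 L mol⁻¹ s⁻¹, Ea = 37.0 kJ mol⁻¹)
    (constants at 25 °C)

At 50.0 min, Sunday's flask holds 0% of its partner free and 30.0% of the substrate charged as intermediate, and one minus the ceiling is 30.0%.

With 1.6 M of substrate and the same partner, the ceiling falls to 17.5%. That neighbouring flask computes to 17.5% target, with 82.5% as intermediate.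

The earlier runs and the new flask come from a simulation for an exercise; the scatter is artificial.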